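**Retrosynthetic overview**
1. The enamide N–C(ring) bond is cut first: a copper-catalysed vinyl amidation joins a ring 2-iodoenone and a primary (2E,4S,6S)-enamide, followed by ester and acetal removal.
2. The iodoenone comes from α-iodination of a cis-fused dioxolane enone, made by enantioselective acetalization/oxa-Michael desymmetrization of an achiral p-quinol (sets both ring stereocentres).
3. The p-quinol comes from oxidative dearomatization of a 4-alkylphenol, assembled by B-alkyl Suzuki coupling of methyl pent-4-enoate with 4-iodophenol.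
4. The enamide comes from its methyl ester, made by a nickel hydride γ-selective hydroalkylation of methyl pentadienoate with (S)-1-iodo-2,4-dimethylpentane (sets C4); C6 comes from (R)-3-bromo-2-methylpropan-1-ol.
5. Ring order: the carbocycle is the benzene ring of 4-iodophenol, dearomatized in step 2; the temporary dioxolane ring is closed in step 3 and opened in step 11.

Assumption: where a chiral catalyst is named, the antipode that delivers the drawn configuration is meant (sense to be confirmed on the first run), and the acetal carbon of 7, 8, 17, 18 and 19 is carried as an epimer mixture because it is removed at the end.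

**Step 1**
Reactants: 1 methyl pent-4-enoate; 2 4-iodophenol
Product: 4 methyl 5-(4-hydroxyphenyl)pentanoate, via B-alkyl-9-BBN adduct 3 (not isolated)
Conditions: 1, 9-BBN-H, THF, 0 °C → rt; then 2, PdCl2(dppf) (3 mol%), K3PO4 (3 equiv, aq.), DMF, 50 °C
Reagents that add atoms: none
Why: Anti-Markovnikov hydroboration of the terminal alkene followed by B-alkyl Suzuki–Miyaura coupling with the aryl iodide at zerovalent palladium (dppf suppresses β-hydride elimination); no stereocentre is formed.

**Step 2**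
Reactants: 4 methyl 5-(4-hydroxyphenyl)pentanoate
Product: 5 methyl 5-(1-hydroxy-4-oxocyclohexa-2,5-dien-1-yl)pentanoate
Conditions: PhI(OAc)2 (1.2 equiv), MeCN/H2O (3:1), 0 °C
Reagents that add atoms: water, SMILES O
Why: Trivalent-iodine oxidative dearomatization, in which the phenol is oxidized to a phenoxenium equivalent that water captures at the para carbon, giving the achiral p-quinol.

**Step 3**
Reactants: 5 methyl 5-(1-hydroxy-4-oxocyclohexa-2,5-dien-1-yl)pentanoate
Product: 7 methyl 5-[(3aS,7aR)-2-(4-methoxyphenyl)-5-oxo-3a,4,5,7a-tetrahydro-1,3-benzodioxol-7a-yl]pentanoate (cis-fused dioxolane; epimers at C2), via hemiacetal 6 (not isolated)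
Conditions: 4-MeOC6H4CHO (3 equiv), 3,3'-bis(2,4,6-triisopropylphenyl)-1,1'-binaphthyl-2,2'-diyl hydrogen phosphate (10 mol%; the antipode that gives (3aS,7aR)-7), 1,2-dichloroethane, 40 °C
Reagents that add atoms: 4-methoxybenzaldehyde, SMILES COc1ccc(C=O)cc1
Why: Chiral phosphoric acid catalysed acetalization/oxa-Michael desymmetrization cascade, in which the OH of hemiacetal 6 adds 5-exo to one of the two enantiotopic enone arms inside the chiral hydrogen-bonded pocket; this fixes C7a (R), and because the five-membered ring must be cis-fused it also fixes C3a (S).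

**Step 4**
Reactants: 7 methyl 5-[(3aS,7aR)-2-(4-methoxyphenyl)-5-oxo-3a,4,5,7a-tetrahydro-1,3-benzodioxol-7a-yl]pentanoate
Product: 8 methyl 5-[(3aS,7aR)-6-iodo-2-(4-methoxyphenyl)-5-oxo-3a,4,5,7a-tetrahydro-1,3-benzodioxol-7a-yl]pentanoate
Conditions: I2 (2.5 equiv), pyridine/CH2Cl2 (1:1), 0 °C → rt, dark
Reagents that add atoms: iodine, SMILES II
Why: Johnson α-iodination of the only enone (Baylis–Hillman-type sequence of pyridine β-addition, enolate iodination and pyridine elimination); the stereocentres are not touched.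

**Step 5**
Reactants: 9 (R)-3-bromo-2-methylpropan-1-ol
Product: 12 (S)-2,4-dimethylpentan-1-ol, via bromo alkoxide 10 (not isolated), via coupled alkoxide 11 (not isolated)
Conditions: i-PrMgCl (2.5 equiv), Li2CuCl4 (5 mol%), THF, −78 → 0 °C; 1 M HCl work-up
Reagents that add atoms: isopropylmagnesium chloride, SMILES CC(C)[Mg]Cl
Why: Kochi-type copper-catalysed sp3–sp3 cross-coupling of the primary bromide (as its magnesium alkoxide) with the secondary Grignard reagent; the stereocentre is a spectator and its descriptor changes from R to S only through the CIP priority change.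

**Step 6**
Reactants: 12 (S)-2,4-dimethylpentan-1-ol
Product: 13 (S)-1-iodo-2,4-dimethylpentane
Conditions: I2, PPh3, imidazole, CH2Cl2, 0 °C → rt
Reagents that add atoms: iodine, SMILES II
Why: Appel iodination of a primary alcohol by SN2 at CH2, leaving the adjacent stereocentre untouched.

**Step 7**
Reactants: 13 (S)-1-iodo-2,4-dimethylpentane; 14 methyl (E)-penta-2,4-dienoate
Product: 15 methyl (2E,4S,6S)-4,6,8-trimethylnon-2-enoate
Conditions: 14 (2 equiv, slow addition), NiBr2(dme) (10 mol%), 2,6-bis[4-(2-phenylethyl)-4,5-dihydro-1,3-oxazol-2-yl]pyridine (12 mol%; the enantiomer that delivers 15), (EtO)2MeSiH (2.5 equiv), KF (2.5 equiv), DMA/t-BuOH (4:1), 0 °C → rt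
Reagents that add atoms: none
Why: Proposed new method: a nickel hydride (from the nickel/Pybox complex, silane and fluoride) should add across the terminal alkene of 14 with hydride to C5, giving the ester-conjugated 1-(methoxycarbonyl)-3-methylallyl nickel species that is also the intermediate of the known nickel/Pybox enantioconvergent Negishi coupling of racemic γ-chloro enoates, where C–C bond formation occurs at the γ carbon with E geometry; monovalent nickel abstracts iodine from 13, the primary radical is captured, and ligand-controlled reductive elimination from trivalent nickel forms C4–C5 and sets C4 (S) under catalyst control while the remote C6 centre is untouched; the closest known reaction types are NiH-catalysed enantioselective reductive hydroalkylation of alkenes with alkyl iodides and nickel-catalysed hydrofunctionalization of 1,3-dienes, neither shown for γ-selective alkylation of a conjugated dienoate.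

**Step 8**
Reactants: 15 methyl (2E,4S,6S)-4,6,8-trimethylnon-2-enoate
Product: 16 (2E,4S,6S)-4,6,8-trimethylnon-2-enamide
Conditions: Me3Al (3 equiv), NH4Cl (3 equiv), toluene, 0 → 50 °C; 1 M HCl work-up
Reagents that add atoms: ammonium chloride, SMILES [NH4+].[Cl-]
Why: Weinreb-type aluminium amide aminolysis, in which MeAl(Cl)NH2 made in the flask converts the methyl ester into the primary amide by 1,2-addition without conjugate addition or epimerization at C4.

**Step 9**
Reactants: 8 methyl 5-[(3aS,7aR)-6-iodo-2-(4-methoxyphenyl)-5-oxo-3a,4,5,7a-tetrahydro-1,3-benzodioxol-7a-yl]pentanoate; 16 (2E,4S,6S)-4,6,8-trimethylnon-2-enamide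
Product: 17 methyl 5-[(3aS,7aR)-2-(4-methoxyphenyl)-5-oxo-6-{[(2E,4S,6S)-4,6,8-trimethylnon-2-enoyl]amino}-3a,4,5,7a-tetrahydro-1,3-benzodioxol-7a-yl]pentanoate
Conditions: CuI (10 mol%), N,N'-dimethylethylenediamine (20 mol%), Cs2CO3 (1.5 equiv), THF, 50 °C
Reagents that add atoms: none
Why: Goldberg–Buchwald copper-catalysed vinyl amidation, in which the diamine-ligated monovalent copper amidate of 16 reacts at the activated α-iodoenone C–I bond to form the enamide C–N bond with retention of both alkenes and no change at any stereocentre.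

**Step 10**
Reactants: 17 methyl 5-[(3aS,7aR)-2-(4-methoxyphenyl)-5-oxo-6-{[(2E,4S,6S)-4,6,8-trimethylnon-2-enoyl]amino}-3a,4,5,7a-tetrahydro-1,3-benzodioxol-7a-yl]pentanoate
Product: 19 5-[(3aS,7aR)-2-(4-methoxyphenyl)-5-oxo-6-{[(2E,4S,6S)-4,6,8-trimethylnon-2-enoyl]amino}-3a,4,5,7a-tetrahydro-1,3-benzodioxol-7a-yl]pentanoic acid, via trimethylstannyl ester 18 (not isolated)
Conditions: Me3SnOH (6 equiv), 1,2-dichloroethane, 70 °C; cold 0.05 M HCl wash
Reagents that add atoms: trimethyltin hydroxide, SMILES C[Sn](C)(C)O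
Why: Trimethyltin hydroxide ester hydrolysis (tin-assisted acyl–oxygen cleavage under near-neutral conditions) cleaves the methyl ester without the hydroxide-induced retro-oxa-Michael or β-elimination of the β-alkoxy ketone.

**Step 11**
Reactants: 19 5-[(3aS,7aR)-2-(4-methoxyphenyl)-5-oxo-6-{[(2E,4S,6S)-4,6,8-trimethylnon-2-enoyl]amino}-3a,4,5,7a-tetrahydro-1,3-benzodioxol-7a-yl]pentanoic acid
Product: 20 Salternamide E, 5-[(1R,6S)-1,6-dihydroxy-4-oxo-3-{[(2E,4S,6S)-4,6,8-trimethylnon-2-enoyl]amino}cyclohex-2-en-1-yl]pentanoic acid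
Conditions: AcOH/THF/H2O (3:1:1), rt → 35 °C
Reagents that add atoms: none
Why: Mild acid hydrolysis of the electron-rich p-methoxybenzylidene acetal (stabilized oxocarbenium) releases the cis-diol without ionizing the tertiary C–O bond or hydrolysing the enamide; no stereocentre is touched.

**Compound list**
1 | methyl pent-4-enoate | C=CCCC(=O)OC | starting material
2 | 4-iodophenol | Oc1ccc(I)cc1 | starting material
3 | methyl 5-(9-borabicyclo[3.3.1]nonan-9-yl)pentanoate | COC(=O)CCCCB1C2CCCC1CCC2 | intermediate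
4 | methyl 5-(4-hydroxyphenyl)pentanoate | COC(=O)CCCCc1ccc(O)cc1 | intermediate
5 | methyl 5-(1-hydroxy-4-oxocyclohexa-2,5-dien-1-yl)pentanoate | COC(=O)CCCCC1(O)C=CC(=O)C=C1 | intermediate
6 | methyl 5-{1-[hydroxy(4-methoxyphenyl)methoxy]-4-oxocyclohexa-2,5-dien-1-yl}pentanoate (hemiacetal) | COC(=O)CCCCC1(OC(O)c2ccc(OC)cc2)C=CC(=O)C=C1 | intermediate
7 | methyl 5-[(3aS,7aR)-2-(4-methoxyphenyl)-5-oxo-3a,4,5,7a-tetrahydro-1,3-benzodioxol-7a-yl]pentanoate | O=C1C=C[C@@]2(CCCCC(=O)OC)OC(c3ccc(OC)cc3)O[C@H]2C1 | intermediate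
8 | methyl 5-[(3aS,7aR)-6-iodo-2-(4-methoxyphenyl)-5-oxo-3a,4,5,7a-tetrahydro-1,3-benzodioxol-7a-yl]pentanoate | O=C1C(I)=C[C@@]2(CCCCC(=O)OC)OC(c3ccc(OC)cc3)O[C@H]2C1 | intermediate
9 | (R)-3-bromo-2-methylpropan-1-ol | OC[C@@H](C)CBr | starting material
10 | chloromagnesium (2R)-3-bromo-2-methylpropan-1-olate | Cl[Mg]OC[C@@H](C)CBr | intermediate
11 | chloromagnesium (2S)-2,4-dimethylpentan-1-olate | CC(C)C[C@H](C)CO[Mg]Cl | intermediate
12 | (S)-2,4-dimethylpentan-1-ol | CC(C)C[C@H](C)CO | intermediate
13 | (S)-1-iodo-2,4-dimethylpentane | CC(C)C[C@H](C)CI | intermediate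
14 | methyl (E)-penta-2,4-dienoate | C=C/C=C/C(=O)OC | starting material
15 | methyl (2E,4S,6S)-4,6,8-trimethylnon-2-enoate | CC(C)C[C@H](C)C[C@H](C)/C=C/C(=O)OC | intermediate
16 | (2E,4S,6S)-4,6,8-trimethylnon-2-enamide | CC(C)C[C@H](C)C[C@H](C)/C=C/C(N)=O | intermediate
17 | methyl 5-[(3aS,7aR)-2-(4-methoxyphenyl)-5-oxo-6-{[(2E,4S,6S)-4,6,8-trimethylnon-2-enoyl]amino}-3a,4,5,7a-tetrahydro-1,3-benzodioxol-7a-yl]pentanoate | CC(C)C[C@H](C)C[C@H](C)/C=C/C(=O)NC1=C[C@@]2(CCCCC(=O)OC)OC(c3ccc(OC)cc3)O[C@H]2CC1=O | intermediate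
18 | trimethylstannyl 5-[(3aS,7aR)-2-(4-methoxyphenyl)-5-oxo-6-{[(2E,4S,6S)-4,6,8-trimethylnon-2-enoyl]amino}-3a,4,5,7a-tetrahydro-1,3-benzodioxol-7a-yl]pentanoate | CC(C)C[C@H](C)C[C@H](C)/C=C/C(=O)NC1=C[C@@]2(CCCCC(=O)O[Sn](C)(C)C)OC(c3ccc(OC)cc3)O[C@H]2CC1=O | intermediate
19 | 5-[(3aS,7aR)-2-(4-methoxyphenyl)-5-oxo-6-{[(2E,4S,6S)-4,6,8-trimethylnon-2-enoyl]amino}-3a,4,5,7a-tetrahydro-1,3-benzodioxol-7a-yl]pentanoic acid | CC(C)C[C@H](C)C[C@H](C)/C=C/C(=O)NC1=C[C@@]2(CCCCC(=O)O)OC(c3ccc(OC)cc3)O[C@H]2CC1=O | intermediate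
20 | Salternamide E, 5-[(1R,6S)-1,6-dihydroxy-4-oxo-3-{[(2E,4S,6S)-4,6,8-trimethylnon-2-enoyl]amino}cyclohex-2-en-1-yl]pentanoic acid | CC(C)C[C@H](C)C[C@H](C)/C=C/C(=O)NC1=C[C@](O)(CCCCC(=O)O)[C@@H](O)CC1=O | target

**Step count**
Total steps: 11 (core branch steps 1–4, side-chain branch steps 5–8, joined in step 9, then steps 10 and 11).
Longest linear sequence: 7 steps (steps 1, 2, 3, 4, 9, 10, 11; the side-chain branch 5, 6, 7, 8, 9, 10, 11 is equally long).

**Three steps most likely to fail**

Step 7 (the proposed new hydroalkylation). The risks are α- instead of γ-alkylation, simple conjugate reduction of 14, reduction of 13, and insufficient catalyst control at C4. The fallback uses known chemistry, sets out from iodide 13 and comes back at ester 15. But-3-en-2-ol and methyl acrylate are joined by cross-metathesis (second-generation Grubbs catalyst (SIMes)(PCy3)Cl2Ru=CHPh, CH2Cl2, 40 °C) to give racemic methyl (E)-4-hydroxypent-2-enoate F1. MsCl/Et3N and then LiCl in DMF convert it into racemic methyl (E)-4-chloropent-2-enoate F2. Iodide 13 is inserted with zinc dust (cat. I2, DMA, 70 °C) to give [(2S)-2,4-dimethylpentyl]zinc iodide F3. The known nickel/Pybox enantioconvergent Negishi coupling of the racemic secondary allylic chloride with the alkylzinc (NiCl2(dme), 2,6-bis[(4R)-4-(2-phenylethyl)-4,5-dihydro-1,3-oxazol-2-yl]pyridine, NaCl, DMA/DMF, −10 °C) then joins F2 and F3 at the γ carbon to give 15.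

Step 3 (desymmetrization). The risks are slow hemiacetal formation with the electron-rich aromatic aldehyde and an enantiomeric excess below what the route needs. The fallback sets out from p-quinol 5 and comes back at acetal 7. Compound 5 is treated with phenylboronic acid and a cinchona-derived bifunctional amine–thiourea catalyst (toluene, 4 Å sieves, rt), so that the boronic acid hemiester delivers its B–OH oxygen intramolecularly to one enone arm. This gives the cis-fused cyclic boronate methyl 5-[(3aS,7aR)-5-oxo-2-phenyl-3a,4,5,7a-tetrahydro-1,3,2-benzodioxaborol-7a-yl]pentanoate F4. Transesterification with pinacol frees the cis-diol methyl 5-[(1R,6S)-1,6-dihydroxy-4-oxocyclohex-2-en-1-yl]pentanoate F5, which can be recrystallized to raise the enantiomeric purity. 4-Methoxybenzaldehyde dimethyl acetal with PPTS in CH2Cl2 then gives 7.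

Step 9 (copper-catalysed amidation). The risk is base-induced retro-oxa-Michael opening or β-elimination of the β-alkoxy ketone under carbonate at 50 °C, and sluggish coupling next to the quaternary centre. The fallback sets out from iodoenone 8 and ester 15 and comes back at 17. Base-free copper-catalysed azidation of 8 (NaN3, CuI, sodium ascorbate, N,N'-dimethylethylenediamine, EtOH/H2O, rt) gives methyl 5-[(3aS,7aR)-6-azido-2-(4-methoxyphenyl)-5-oxo-3a,4,5,7a-tetrahydro-1,3-benzodioxol-7a-yl]pentanoate F6. Staudinger reduction (PPh3, THF/H2O) gives the 2-amino enone methyl 5-[(3aS,7aR)-6-amino-2-(4-methoxyphenyl)-5-oxo-3a,4,5,7a-tetrahydro-1,3-benzodioxol-7a-yl]pentanoate F7. In parallel, 15 is saponified (LiOH, THF/H2O, then acid) to (2E,4S,6S)-4,6,8-trimethylnon-2-enoic acid F8 and converted with oxalyl chloride and cat. DMF into (2E,4S,6S)-4,6,8-trimethylnon-2-enoyl chloride F9. N-Acylation of F7 with F9 (pyridine, CH2Cl2, 0 °C) gives 17.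

**Further compounds**
F1 | step 7 | methyl (E)-4-hydroxypent-2-enoate (racemic) | CC(O)/C=C/C(=O)OC
F2 | step 7 | methyl (E)-4-chloropent-2-enoate (racemic) | CC(Cl)/C=C/C(=O)OC
F3 | step 7 | [(2S)-2,4-dimethylpentyl]zinc iodide | CC(C)C[C@H](C)C[Zn]I
F4 | step 3 | methyl 5-[(3aS,7aR)-5-oxo-2-phenyl-3a,4,5,7a-tetrahydro-1,3,2-benzodioxaborol-7a-yl]pentanoate | O=C1C=C[C@@]2(CCCCC(=O)OC)OB(c3ccccc3)O[C@H]2C1
F5 | step 3 | methyl 5-[(1R,6S)-1,6-dihydroxy-4-oxocyclohex-2-en-1-yl]pentanoate | O=C1C=C[C@](O)(CCCCC(=O)OC)[C@@H](O)C1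
F6 | step 9 | methyl 5-[(3aS,7aR)-6-azido-2-(4-methoxyphenyl)-5-oxo-3a,4,5,7a-tetrahydro-1,3-benzodioxol-7a-yl]pentanoate | [N-]=[N+]=NC1=C[C@@]2(CCCCC(=O)OC)OC(c3ccc(OC)cc3)O[C@H]2CC1=O
F7 | step 9 | methyl 5-[(3aS,7aR)-6-amino-2-(4-methoxyphenyl)-5-oxo-3a,4,5,7a-tetrahydro-1,3-benzodioxol-7a-yl]pentanoate | NC1=C[C@@]2(CCCCC(=O)OC)OC(c3ccc(OC)cc3)O[C@H]2CC1=O
F8 | step 9 | (2E,4S,6S)-4,6,8-trimethylnon-2-enoic acid | CC(C)C[C@H](C)C[C@H](C)/C=C/C(=O)O
F9 | step 9 | (2E,4S,6S)-4,6,8-trimethylnon-2-enoyl chloride | CC(C)C[C@H](C)C[C@H](C)/C=C/C(=O)Cl
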